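You read the maple flask at 8.0 d, but its last solid substrate reading, 0 %, stands earlier, at 5.00 d, and from 1.25 d on its target reads flat near 68.9 %. The cedar run has the same charges but is held at −35 °C instead of −20 °C, and from 2.50 d on its target reads flat near 77.4 %.

in all of them: solid substrate 0.20 M

| flask | reagent | temperature | remark | time |
|---|---|---|---|---|
| maple | 0.20 M | −20 °C | the very flask that is asked about, followed so far |  |
| cedar | 0.20 M | −35 °C | run made earlier |  |
| flask | 0.200 M | −20 °C |  | 8.0 d |

| run | time / d | target / % | solid substrate / % |
|---|---|---|---|
| maple | 0.417 | 51.4 | 20.2 |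
| maple | 1.25 | 69.2 | 1.0 |
| maple | 2.00 | 69.6 | 0 |
| maple | 3.00 | 68.1 | 2.6 |
| maple | 5.00 | 68.8 | 0 |
| cedar | 0.833 | 54.2 | 29.4 |
| cedar | 2.50 | 77.3 | 0 |
| cedar | 4.00 | 78.0 | 0.6 |
| cedar | 6.00 | 77.1 | 0.3 |
| cedar | 10.0 | 77.3 | 0.6 |

(scatter of a reading: 1 percentage point)

- zeta: at 8.0 d add reagent, 100 % of the amount charged, then wait 2.5 d
- beta: at 8.0 d raise the temperature by 25 K, then wait 2.5 d
- delta: change nothing and wait 2.5 d more

- additions leave the volume as it is
- the numbers in the tables scatter by 1 percentage point (one standard deviation)
- at the start none of the solid substrate is in solution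
- a reading or a percentage of target counts all its forms, free or not

1. target, in percent of the solid substrate first charged, at 8.0 d
2. the remedy with the largest gain of target, or "none" below 2 percentage points (zeta / beta / delta / none)
3. target present, in percent of the solid substrate first charged, after zeta
4. target present, in percent of the solid substrate first charged, after delta

Each run goes flat once its solid substrate reads about zero (0 % in maple, 0 % in cedar), so what separates them is how the substrate divided on its way out. Treat that as a branch point and define the odds O, target over what is not target, a selectivity factor for the whole run: 2.22 in maple, 3.43 in cedar. Temperature acts on rates through exponentials, so work in powers of ten. Let D be the decades by which the odds of the cedar run at −35 °C stand above those of the maple run at −20 °C, 0.189. Cedar ends higher than maple because the odds fall on warming, which means the loss branch gains on the target branch.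

My own reckoning for 8.0 d: hardly any solid substrate remains to divide, so O stays at its plateau, target stays near 68.9 %, and I expect each remedy to gain less than 2 percentage points.

The forecast gives 68.9 % (67.8 % to 70 %), 68.9 % after zeta (65 % to 70.5 %), 68.9 % after delta (67.6 % to 70 %) and best none, on this ground: “Waiting changes nothing, so no remedy helps.”

The flask gives 68.7 %, with 68.7 % after zeta, 68.7 % after delta and best none. At 8.00 d it holds 23.5 % as self-condensation product and 7.82 % as side product.

    2 dissolved substrate → side product (k = 30.0 M⁻¹ h⁻¹, Ea = 60.0 kJ mol⁻¹)
    dissolved substrate + reagent → target (k = 22.0 M⁻¹ h⁻¹, Ea = 54.0 kJ mol⁻¹)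
    reagent ⇌ dormant form (K = 0.810, k = 0.0130 h⁻¹, Ea = 83.0 kJ mol⁻¹, ΔH = −26.0 kJ mol⁻¹)
    solid substrate ⇌ dissolved substrate, rate k4*(cs4 - [dissolved substrate]) while solid is left; crystals form when [dissolved substrate] > cs4 (solubility = 15.0 mM, k = 1.00 h⁻¹)
    solid product ⇌ target, rate k5*(cs5 - [target]) while solid is left; crystals form when [target] > cs5 (solubility = 0.0790 M, k = 31.0 h⁻¹)
    2 solid substrate → self-condensation product (k = 0.170 M⁻¹ h⁻¹, Ea = 73.0 kJ mol⁻¹)
    (constants at −20 °C)

The odds of this flask are 2.19, which is 0.340 in decades. The neighbour kept at −5 °C lies as far above maple as maple lies above cedar, so taking off one more D of 0.189 gives 0.151 decades, odds of 1.42 and target 58.6 %. The computed neighbour holds 44.7 %, less than that step gives, with 53.7 % as self-condensation product.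

The readings were computed with constants of no real substance; scatter was added.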